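**Plan**

1. Difficulty: the ring is a pseudo-symmetric 2,5-dioxygenated 1,4-benzoquinone. OH, C16H33, OMe and H must stand in one fixed order (C2, C3, C5, C6), so arene-first routes have to distinguish two nearly equal oxygens and two nearly equal CH sites.
2. Enabling feature: ring atoms C1(=O)-C2(OH)=C3(C16H33)-C4(=O) are four contiguous carbons, three of them oxygenated. This is the squaric acid skeleton with C1 bonded to C4, and C5(OMe)=C6H is methyl vinyl ether, so the six-membered ring is a ring-expanded cyclobutenone.
3. Cuts (retro): O-tBu stands in for the C2 hydroxyl. Cutting ring bond C4-C5 (retro-6π) and re-forming a transannular C1-C4 bond (retro-4π) gives a 4-hydroxy-4-(2-methoxyvinyl)cyclobutenone. Then C1-C6 is cut (vinyllithium + carbonyl), and C3-C1' (Grignard + squarate).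
4. Forward: the squarate diester and the C16 Grignard reagent give the alkylcyclobutenedione, and (Z)-2-methoxyvinyllithium adds to its only ketone-like carbonyl. Heat releases the ring strain (4π opening, 6π closure) and forms the only ring of the target with all four substituents in place. Ag2O and TFA finish.
5. The two-carbon unit enters as an alkene, not as methoxyacetylene. The concerted 6π closure has no five-membered alternative, whereas an ynol ether is polarised towards 5-exo closure of the enyne-ketene.
6. Stereochemistry: the target is achiral. The carbinol centre and the Z-alkene of the precursor are transient and are erased on aromatisation.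

Key step: step 4

Remark: the SMILES holds no stereocentre and no stereogenic double bond, so the "single enantiomer" is the achiral compound itself; di-tert-butyl squarate is taken as a purchasable squarate diester.

**Route**

Step 1
Reactants: 1 1-bromohexadecane; 2 di-tert-butyl squarate (3,4-di-tert-butoxycyclobut-3-ene-1,2-dione)
Product: 6 3-tert-butoxy-4-hexadecylcyclobut-3-ene-1,2-dione, via hexadecylmagnesium bromide 3 (not isolated), via bromomagnesium alkoxide 4 (not isolated), via tertiary trifluoroacetate 5 (not isolated)
Conditions: 1, Mg, THF, 50 °C; add to 2, THF, -78 to -40 °C; (CF3CO)2O, -78 to 0 °C; aq NaHCO3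
Reagents that add atoms: none
Why: Grignard 1,2-addition to one of the two equivalent squarate carbonyls, trifluoroacetylation of the tertiary alkoxide and ionisation to the alkoxy-stabilised cyclobutenyl cation, which sheds a tert-butyl cation as isobutene, is the standard addition-collapse route from dialkyl squarates to 3-alkoxy-4-alkylcyclobutenediones, and no stereocentre remains.

Step 2
Reactants: 7 methyl vinyl ether
Product: 9 (Z)-1-bromo-2-methoxyethene, via 1,2-dibromo-1-methoxyethane 8 (not isolated)
Conditions: Br2, CH2Cl2, -78 °C; i-Pr2NEt, -78 °C to reflux; distillation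
Reagents that add atoms: bromine, BrBr
Why: Electrophilic bromination of the enol ether followed by base-induced loss of HBr from the α-bromo ether is the classical preparation of 2-bromovinyl ethers, should favour the Z isomer (cis effect), and the geometry is in any case erased in step 4.

Step 3
Reactants: 9 (Z)-1-bromo-2-methoxyethene; 6 3-tert-butoxy-4-hexadecylcyclobut-3-ene-1,2-dione
Product: 12 3-tert-butoxy-2-hexadecyl-4-hydroxy-4-[(Z)-2-methoxyethenyl]cyclobut-2-en-1-one (racemic), via (Z)-2-methoxyvinyllithium 10 (not isolated), via lithium alkoxide 11 (not isolated)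
Conditions: 9, t-BuLi (2 equiv), Et2O, -78 °C; cannulate into 6, THF, -78 °C; H2O (NaHCO3-buffered), -78 °C; plug of Et3N-deactivated silica
Reagents that add atoms: none
Why: Bromine-lithium exchange with retention gives the configurationally stable (Z)-2-alkoxyvinyllithium, which should add 1,2 to C2=O of 6 (next to the tert-butoxy carbon) because C1=O is deactivated as a vinylogous ester (tBuO-C3=C4-C1=O); the new carbinol centre is racemic and is destroyed in step 4.

Step 4
Reactants: 12 3-tert-butoxy-2-hexadecyl-4-hydroxy-4-[(Z)-2-methoxyethenyl]cyclobut-2-en-1-one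
Product: 16 2-tert-butoxy-3-hexadecyl-5-methoxycyclohexa-2,5-diene-1,4-dione, via dienylketene 13 (not isolated), via cyclohexadienone 14 (not isolated), via hydroquinone 15 (not isolated)
Conditions: PhMe (0.01 M), 110 °C, Ar; cool, Ag2O, rt
Reagents that add atoms: none
Why: Heat opens the strained cyclobutenone by conrotatory 4π cleavage of the bond between the carbinol carbon and the carbonyl carbon, and the donor hydroxyl turns outward (torquoselectivity), so the methoxyvinyl arm turns inward and dienylketene 13 forms with the ketene and vinyl termini cis on the central double bond. A thermally allowed disrotatory 6π electrocyclisation then bonds the ketene carbon (C4 of the target) to the methoxy-bearing vinyl terminus (C5) and closes the only ring formed, the six-membered carbocycle; enolisation of cyclohexadienone 14 gives hydroquinone 15, and Ag2O removes two hydrogens to give 16. The closest known reaction type is the thermal ring expansion of 4-alkenyl- and 4-aryl-4-hydroxycyclobutenones to hydroquinones followed by oxidation to the quinone, the alkenyl counterpart of the Moore rearrangement. No lasting stereocentre is created: the carbinol centre of 12 is lost on ring opening and C6 of 14 on enolisation, so neither the racemic nature of 12 nor its alkene geometry matters. The selectivity needed is regiochemical and is fixed by the substrate because the six atoms keep their sequence: hexadecyl ends between the ketene-derived carbonyl and the tert-butoxy carbon, methoxy on the other side of that same carbonyl, and hydrogen next to the carbinol-derived carbonyl. High dilution and a neutral aprotic medium should keep the ketene from intermolecular capture and let the aromatising enolisation of 14 outrun loss of methanol.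

Step 5
Reactants: 16 2-tert-butoxy-3-hexadecyl-5-methoxycyclohexa-2,5-diene-1,4-dione
Product: 17 3-hexadecyl-2-hydroxy-5-methoxycyclohexa-2,5-diene-1,4-dione (target, CNP0125193.0)
Conditions: CF3CO2H, CH2Cl2, 0 °C to rt
Reagents that add atoms: none
Why: Acid-mediated E1 cleavage of the tert-butyl vinylogous ester (tert-butyl ether deprotection) should release isobutene and the C2 hydroxyl, while the C5 methyl ether cannot ionise in anhydrous acid and stays.

**Compound list**

1 | 1-bromohexadecane | CCCCCCCCCCCCCCCCBr | starting material
2 | di-tert-butyl squarate (3,4-di-tert-butoxycyclobut-3-ene-1,2-dione) | CC(C)(C)OC1=C(OC(C)(C)C)C(=O)C1=O | starting material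
3 | hexadecylmagnesium bromide | CCCCCCCCCCCCCCCC[Mg]Br | intermediate
4 | bromomagnesium 2,3-di-tert-butoxy-1-hexadecyl-4-oxocyclobut-2-en-1-olate (racemic) | CCCCCCCCCCCCCCCCC1(O[Mg]Br)C(OC(C)(C)C)=C(OC(C)(C)C)C1=O | intermediate
5 | 2,3-di-tert-butoxy-1-hexadecyl-4-oxocyclobut-2-en-1-yl trifluoroacetate (racemic) | CCCCCCCCCCCCCCCCC1(OC(=O)C(F)(F)F)C(OC(C)(C)C)=C(OC(C)(C)C)C1=O | intermediate
6 | 3-tert-butoxy-4-hexadecylcyclobut-3-ene-1,2-dione | CCCCCCCCCCCCCCCCC1=C(OC(C)(C)C)C(=O)C1=O | intermediate
7 | methyl vinyl ether | COC=C | starting material
8 | 1,2-dibromo-1-methoxyethane (racemic) | COC(Br)CBr | intermediate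
9 | (Z)-1-bromo-2-methoxyethene | CO/C=C\Br | intermediate
10 | (Z)-2-methoxyvinyllithium | [Li]/C=C\OC | intermediate
11 | lithium alkoxide of 12 (racemic) | CCCCCCCCCCCCCCCCC1=C(OC(C)(C)C)C(O[Li])(/C=C\OC)C1=O | intermediate
12 | 3-tert-butoxy-2-hexadecyl-4-hydroxy-4-[(Z)-2-methoxyethenyl]cyclobut-2-en-1-one (racemic) | CCCCCCCCCCCCCCCCC1=C(OC(C)(C)C)C(O)(/C=C\OC)C1=O | intermediate
13 | (3Z,5Z)-3-tert-butoxy-2-hexadecyl-4-hydroxy-6-methoxyhexa-1,3,5-trien-1-one (dienylketene) | CCCCCCCCCCCCCCCCC(=C=O)/C(OC(C)(C)C)=C(O)\C=C/OC | intermediate
14 | 3-tert-butoxy-2-hexadecyl-4-hydroxy-6-methoxycyclohexa-2,4-dien-1-one (racemic) | CCCCCCCCCCCCCCCCC1=C(OC(C)(C)C)C(O)=CC(OC)C1=O | intermediate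
15 | 2-tert-butoxy-3-hexadecyl-5-methoxybenzene-1,4-diol | CCCCCCCCCCCCCCCCc1c(O)c(OC)cc(O)c1OC(C)(C)C | intermediate
16 | 2-tert-butoxy-3-hexadecyl-5-methoxycyclohexa-2,5-diene-1,4-dione | CCCCCCCCCCCCCCCCC1=C(OC(C)(C)C)C(=O)C=C(OC)C1=O | intermediate
17 | 3-hexadecyl-2-hydroxy-5-methoxycyclohexa-2,5-diene-1,4-dione | CCCCCCCCCCCCCCCCC1=C(O)C(=O)C=C(OC)C1=O | target

**Totals**

Total step count: 5. Longest linear sequence: 4 (steps 1, 3, 4, 5; step 2 feeds step 3).

**Steps most likely to fail**

Step 4 (key step).
- What may go wrong:
  - Methanol may be lost from the cyclohexadienone stage before it enolises, pushed out by the C4 hydroxyl.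
  - A polar five-membered closure may occur through the nucleophilic β-carbon of the enol ether.
  - The ketene may be captured by a hydroxyl group of a second molecule.
- Fallback: the methoxy group is taken out of the pericyclic event and installed after the ring exists.
  - Setting out from 6, ethynylmagnesium bromide (THF, -78 °C) should add to the same ketone-like carbonyl to give 3-tert-butoxy-4-ethynyl-2-hexadecyl-4-hydroxycyclobut-2-en-1-one F1.
  - A Moore rearrangement (p-xylene, reflux) of this terminal alkyne, which carries no substituent that favours five-membered closure, should give 2-tert-butoxy-3-hexadecylcyclohexa-2,5-diene-1,4-dione F2 directly at the quinone level.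
  - Conjugate addition of methanol (MeOH, ZnCl2, rt) should then occur at C5. This position is β to the C1 carbonyl, the one not deactivated by the vinylogous ester resonance of the C2 alkoxy group.
  - This gives hydroquinone 15, where the fallback rejoins the route ahead of the Ag2O oxidation to 16.

Step 3.
- What may go wrong:
  - The vinyllithium may lose lithium methoxide by β-elimination before it is trapped.
  - The basic reagent may deprotonate the dione at the allylic CH2 of the chain.
  - The doubly allylic carbinol may ionise under trace acid on work-up, with allylic transposition and hydrolysis of the enol ether.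
- Fallback: C5-C6 is brought in as an alkyne and the alkene is set afterwards.
  - Setting out from 6, lithium methoxyacetylide F3 is made in the flask from chloroacetaldehyde dimethyl acetal and LiNEt2 (3 equiv, THF, 0 °C). It is less basic and cannot β-eliminate.
  - It should add at -78 °C to give 3-tert-butoxy-2-hexadecyl-4-hydroxy-4-(methoxyethynyl)cyclobut-2-en-1-one F4.
  - Semihydrogenation at room temperature (H2, Lindlar catalyst, quinoline, EtOAc), as in the Arens-van Dorp sequence, should give the Z enol ether and rejoin the route at 12.

Step 1.
- What may go wrong: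
  - The long-chain Grignard reagent may be poorly soluble at low temperature, so that addition is slow and a second addition occurs on warming.
  - Both tert-butyl groups may be lost during the acid-releasing collapse.
- Fallback: the ring-chain bond is made with an sp nucleophile and saturated afterwards.
  - Setting out from 2, lithium hexadec-1-yn-1-ide F5 (1-hexadecyne, n-BuLi, THF, -78 °C), which is soluble and weakly basic, should give 2,3-di-tert-butoxy-4-(hexadec-1-yn-1-yl)-4-hydroxycyclobut-2-en-1-one F6 after an aqueous quench.
  - Collapse with (CF3CO)2O at -78 °C should give 3-tert-butoxy-4-(hexadec-1-yn-1-yl)cyclobut-3-ene-1,2-dione F7.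
  - Hydrogenation of the triple bond (H2, Pd/C, EtOAc) should leave the tetrasubstituted push-pull ring alkene alone and rejoin the route at 6.

Further compounds
F1 | step 4 | 3-tert-butoxy-4-ethynyl-2-hexadecyl-4-hydroxycyclobut-2-en-1-one (racemic) | CCCCCCCCCCCCCCCCC1=C(OC(C)(C)C)C(O)(C#C)C1=O
F2 | step 4 | 2-tert-butoxy-3-hexadecylcyclohexa-2,5-diene-1,4-dione | CCCCCCCCCCCCCCCCC1=C(OC(C)(C)C)C(=O)C=CC1=O
F3 | step 3 | lithium methoxyacetylide | COC#C[Li]
F4 | step 3 | 3-tert-butoxy-2-hexadecyl-4-hydroxy-4-(methoxyethynyl)cyclobut-2-en-1-one (racemic) | CCCCCCCCCCCCCCCCC1=C(OC(C)(C)C)C(O)(C#COC)C1=O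
F5 | step 1 | lithium hexadec-1-yn-1-ide | CCCCCCCCCCCCCCC#C[Li]
F6 | step 1 | 2,3-di-tert-butoxy-4-(hexadec-1-yn-1-yl)-4-hydroxycyclobut-2-en-1-one (racemic) | CCCCCCCCCCCCCCC#CC1(O)C(OC(C)(C)C)=C(OC(C)(C)C)C1=O
F7 | step 1 | 3-tert-butoxy-4-(hexadec-1-yn-1-yl)cyclobut-3-ene-1,2-dione | CCCCCCCCCCCCCCC#CC1=C(OC(C)(C)C)C(=O)C1=O
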